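## The problem

The target, (4S)-5,8-dihydroxy-4-(4-hydroxy-8-methoxynaphthalen-1-yl)-3,4-dihydronaphthalen-1(2H)-one (26), joins two naphthalene-derived halves through one sp3–sp2 bond, C4–C1′. Ring B (C1–C4, C4a, C8a) is a cyclohexanone fused to ring A (C4a, C5–C8, C8a), a hydroquinone with hydroxyls at C5 and C8. The naphthyl group has a free hydroxyl at C4′ and a methyl ether at C8′, peri to the linkage. C4 is the only stereocentre, so no resident centre can control it and a catalyst must set it; it is doubly benzylic, and any step that makes a cation, radical or carbanion there erases it. The hydroquinone is easily oxidized to a quinone, most of all while the C1 carbonyl is still masked, and the electron-rich naphthalene does not tolerate strong electrophiles or oxidants. The two naphthalene oxygens occupy equivalent positions of a 1,5-dioxygenated naphthalene, yet one must end as OH (para to the linkage) and the other as OMe (peri to it). A late Friedel–Crafts closure of ring B would let the acyl group choose between C8a and C2′ of the naphthalene. The feature that avoids this is that ring A is substituted only at C5 and C8, next to the ring fusion, while C6 and C7 are CH. Ring A is therefore the sum of an alkyne C4a≡C5, an alkyne C8a≡C8 and acetylene, and the two alkynes are tethered through C4–C3–C2–C1, so a 1,7-diyne with boron on both termini can close rings A and B in one cyclotrimerization.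

## Retrosynthesis

**Unmasking (26 ⇐ 25 ⇐ 24 ⇐ 23).** The phenols are not carried free. Removing the benzyl group from O4′ leads to 25. The C5 and C8 hydroxyls are traced to C–B bonds and the C1 carbonyl to a dioxolane, which leads through the hydroquinone ketal 24 to the bis(pinacol boronate) 23. Boron is preferred to ether protection on ring A because aryl boronates are air-stable where the hydroquinone is not, and because they are what a cyclotrimerization of alkynyl boronates delivers. The forward steps must oxidize two hindered C–B bonds without running on to the quinone.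

**Cyclotrimerization (23 ⇐ 21 + 22).** Ring A of 23 is cut at C4a–C8a, C5–C6 and C7–C8, which opens ring B as well and gives the 1,7-diyne 21 and acetylene 22. The neighbouring cuts in ring B (C1–C8a by acylation, C4–C4a by alkylation of an existing arene) need a finished tetrasubstituted benzene and face competition from the naphthalene. Building the arene last has no such choice. 21 is acyclic with one stereocentre. The forward reaction must prefer cross-trimerization with 22, tolerate two alkynyl boronates and leave the propargylic C4–H alone.

**Boron on the alkynes (21 ⇐ 19 ⇐ 18).** The two C(sp)–B bonds are cut to the terminal diyne 19, and this in turn to the bis-silyl diyne 18. Borylation is placed directly before the key step because alkynyl boronates hydrolyse easily. Silicon protects both alkynes until then. The forward step needs two acetylide anions without loss of the more weakly acidic C4–H.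

**C1 and its alkyne (18 ⇐ 17 ⇐ 15 + 8).** The dioxolane of 18 comes from the ynone 17, and the C1–C8a bond of 17 is cut to the N-methoxy-N-methylamide 15 and trimethylsilylacetylene 8. An amide of this kind stops acetylide addition at the ketone, which an ester would not. The ketal is needed because step 12 uses an organolithium base.

**One-carbon insertion (15 ⇐ 13 ⇐ 11).** Conjugate addition, used below for C4, leaves the carbonyl carbon two atoms from C4, one short of C1. The C2–C3 bond is therefore made by the 1,2-shift of an Arndt–Eistert homologation, from the diazoketone 13 and the acid 11. Reduction, olefination and re-oxidation sequences reach the same amide in more steps.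

**The stereocentre (11 ⇐ 9 ⇐ 7 + 8).** The C4–C4a bond is cut between the benzylic carbon and an alkynyl group. In the forward sense 8 adds to the alkylidene Meldrum's acid 7 under a chiral rhodium–bisphosphine catalyst to give 9, which is hydrolysed and decarboxylated to 11. Copper systems of this kind are established for arylacetylenes; for a silylacetylene the rhodium system has the precedent and is taken. A propargylic substitution at C4 would pass through a cation stabilized by the electron-rich naphthalene and is rejected.

**Acceptor (7 ⇐ 5 + 6).** The C3=C4 double bond is cut by a Knoevenagel disconnection to the aldehyde 5 and Meldrum's acid 6, which supplies C3 and the carboxyl carbon that later becomes C1.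

**Naphthalene (5 ⇐ 4 ⇐ 3 ⇐ 1).** The formyl C–C bond is cut back to the symmetrical 1,5-dimethoxynaphthalene 1. If the two oxygens were differentiated first, formylation would hit both para positions, since the two alkoxy groups activate equally. Formylating first makes the oxygens different: in 3 only the 4-methoxy group is conjugated with the aldehyde, so it alone is cleaved to 4, which is then benzylated to 5.

## Roads not taken

**Alternative 1:** The cut goes through the naphthol ring at C1′–C8a′ and C4′–C4a′. The furan of the butanoate A2, which already carries C4 and the hydroquinone ring as its dibenzyl ether, would add to 3-methoxybenzyne A3 in a Diels–Alder reaction, and acid would open the oxygen bridge to the naphthol A1. Ester hydrolysis, Friedel–Crafts closure of ring B and debenzylation would follow.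
- Merits: the 4′-hydroxyl and 8′-methyl ether come out differentiated by construction, which the chosen plan must achieve by a selective demethylation (step 2). No gas and no moisture-sensitive boronate is needed.
- Weak points: the aryne and the 2-substituted furan can combine in two orientations, and the one needed puts the methoxy group beside the bulky bridgehead substituent. The stereocentre is furfurylic and benzylic and must survive the acid that opens the bridge. The later acylation can attack C2′ as well as C8a.
- Comparison: this road has fewer steps after its key step. The chosen plan sets against that a ring B closure with no regiochemical choice and a stereocentre that never meets strong acid.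

**Alternative 2:** The cut removes C3–C4 and the bond from C1 to an oxygen on ring A. The ortho-quinone methide A5, generated in situ, would combine with the homoenolate formed from acrolein A6 and a chiral N-heterocyclic carbene in a [4+3] annulation to the lactone A4. The acyl group would then have to move from oxygen to C8a (Fries rearrangement, or ring opening and Friedel–Crafts acylation).
- Merits: in convergence this road is better than the chosen plan, since C4 and three ring B carbons arrive in one catalytic step from simple partners.
- Weak points: a β-unsubstituted enal is prone to self-condensation under carbene catalysis. The quinone methide carries a crowded, electron-rich aryl group on the methide carbon, outside the usual range of this annulation. The acyl transfer needs acid at a doubly benzylic stereocentre and again has C2′ as a competing site.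
- Comparison: the chosen plan is longer, but its one uncertain step runs under neutral conditions and the ketone–arene bond forms without a competing position.

**Alternative 3:** The cut is C2–C3, made as an alkene. The diene A8, with vinyl groups on C4 and on a silyl-protected C1 carbinol, would close to the cis-dihydronaphthalene A7 by ring-closing metathesis with the second-generation Grubbs catalyst. Hydrogenation, desilylation, oxidation at C1 and debenzylation would finish.
- Merits: the metathesis is more certain than a cyclotrimerization, and in this respect the road is superior.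
- Weak points: A8 needs a 1,2,3,4-tetrasubstituted benzene with two different benzylic branches. Its C4 is doubly benzylic and allylic, where ruthenium hydrides can move the double bond into conjugation. A7 can aromatize by loss of silanol, which destroys C4. The C1 stereocentre is made only to be oxidized away.
- Comparison: the chosen plan sets against the safer ring closure a linear build-up of an acyclic precursor and a ring A that is formed with its oxygen handles in place.

Key step: step 13

Remark on the chemistry (assumption): the (R)-ligand is written in step 5 on the assumption that it sends the alkynyl group to the Re face of the alkylidene carbon of 7; if the sense is the opposite, the (S)-ligand is used and nothing else changes.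

Ar = 4-(benzyloxy)-8-methoxynaphthalen-1-yl. C4 keeps the same spatial arrangement from 9 to 26; its descriptor changes between S and R only because the CIP priorities of its neighbours change.

## Route

Step 1
Reactants: 1 1,5-dimethoxynaphthalene
Product: 3 4,8-dimethoxynaphthalene-1-carbaldehyde, via iminium chloride 2 (not isolated)
Conditions: POCl3, DMF, 0 → 90 °C; then aq. NaOAc, rt
Reagents that add atoms: N,N-dimethylformamide, CN(C)C=O; water, O
Why: Vilsmeier–Haack formylation; C4 and C8 of the symmetrical diether are equivalent and each is para to a methoxy group, so only one monoaldehyde can form, and the formyl group deactivates the ring system against a second attack.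

Step 2
Reactants: 3 4,8-dimethoxynaphthalene-1-carbaldehyde
Product: 4 4-hydroxy-8-methoxynaphthalene-1-carbaldehyde
Conditions: NaSEt, DMF, 100 °C; then 1 M HCl
Reagents that add atoms: none
Why: Nucleophilic O-demethylation (SN2 at methyl by thiolate); the 4-oxide is para to the formyl group and leaves as a vinylogous carboxylate, whereas an 8-oxide places charge on C2, C4, C5 and C7 but not on C1, so the 4-methyl ether should be cleaved selectively.

Step 3
Reactants: 4 4-hydroxy-8-methoxynaphthalene-1-carbaldehyde
Product: 5 4-(benzyloxy)-8-methoxynaphthalene-1-carbaldehyde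
Conditions: BnBr, K2CO3, DMF, rt
Reagents that add atoms: benzyl bromide, BrCc1ccccc1
Why: Williamson etherification of the acidic 4-naphthol; the benzyl ether survives organolithium base, rhodium and cobalt catalysis and alkaline peroxide and is removed at the end by hydrogenolysis.

Step 4
Reactants: 5 4-(benzyloxy)-8-methoxynaphthalene-1-carbaldehyde; 6 Meldrum's acid
Product: 7 5-(Ar-methylidene)-2,2-dimethyl-1,3-dioxane-4,6-dione
Conditions: pyrrolidinium acetate (10 mol %), toluene, 50 °C
Reagents that add atoms: none
Why: Knoevenagel condensation; the very acidic methylene of 6 condenses even with electron-rich, hindered aryl aldehydes under amine–acid catalysis and gives the doubly activated acceptor that step 5 needs.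

Step 5
Reactants: 7 5-(Ar-methylidene)-2,2-dimethyl-1,3-dioxane-4,6-dione; 8 trimethylsilylacetylene
Product: 9 5-[(1S)-1-Ar-3-(trimethylsilyl)prop-2-yn-1-yl]-2,2-dimethyl-1,3-dioxane-4,6-dione
Conditions: Rh(acac)(C2H4)2 (5 mol %), (R)-3,5-Xyl-MeO-BIPHEP (5.5 mol %), 8 (5 equiv), 1,4-dioxane, 15 °C
Reagents that add atoms: none
Why: Rhodium-catalysed asymmetric conjugate alkynylation of an alkylidene Meldrum's acid: an alkynyl complex of monovalent rhodium inserts the activated alkene and the rhodium enolate is protonated by the next alkyne. The chiral bisphosphine blocks one face, so the alkynyl group should enter the Re face of the alkylidene carbon and set C4 as (S); the silyl group suppresses alkyne dimerization.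

Step 6
Reactants: 9 5-[(1S)-1-Ar-3-(trimethylsilyl)prop-2-yn-1-yl]-2,2-dimethyl-1,3-dioxane-4,6-dione
Product: 11 (3S)-3-Ar-5-(trimethylsilyl)pent-4-ynoic acid, via malonic acid 10 (not isolated)
Conditions: DMF/H2O (10:1), 100 °C
Reagents that add atoms: water, O
Why: Hydrolysis of the cyclic acylal and thermal decarboxylation of the malonic acid; no base is present and C4 is not α to a carbonyl group, so its configuration is not at risk, and the alkynylsilane is stable to neutral, weakly acidic water.

Step 7
Reactants: 11 (3S)-3-Ar-5-(trimethylsilyl)pent-4-ynoic acid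
Product: 13 (4S)-4-Ar-1-diazo-6-(trimethylsilyl)hex-5-yn-2-one, via mixed anhydride 12 (not isolated)
Conditions: ClCO2Et, Et3N, THF, −15 °C; then CH2N2 (Et2O), 0 °C → rt
Reagents that add atoms: diazomethane, C=[N+]=[N-]; ethyl chloroformate, CCOC(=O)Cl (its atoms remain only in 12)
Why: First half of the Arndt–Eistert homologation: the mixed anhydride acylates diazomethane; the silylalkyne, the aryl ethers and C4 are inert to the reagent.

Step 8
Reactants: 13 (4S)-4-Ar-1-diazo-6-(trimethylsilyl)hex-5-yn-2-one
Product: 15 (4S)-4-Ar-N-methoxy-N-methyl-6-(trimethylsilyl)hex-5-ynamide, via ketene 14 (not isolated)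
Conditions: PhCO2Ag (10 mol %), Et3N, MeNHOMe·HCl, THF, −20 °C → rt, dark
Reagents that add atoms: N,O-dimethylhydroxylamine hydrochloride, CNOC.Cl
Why: Wolff rearrangement: the primary alkyl group shifts to the carbene carbon and the ketene is captured by the hydroxylamine; the migrating carbon is not stereogenic. The former carboxyl carbon becomes C1 and the diazomethane carbon becomes C2.

Step 9
Reactants: 15 (4S)-4-Ar-N-methoxy-N-methyl-6-(trimethylsilyl)hex-5-ynamide; 8 trimethylsilylacetylene
Product: 17 (6S)-6-Ar-1,8-bis(trimethylsilyl)octa-1,7-diyn-3-one, via lithium aminoalkoxide 16 (not isolated)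
Conditions: 8, n-BuLi, THF, −78 °C; then 15, −78 → −20 °C; cold aq. NH4Cl
Reagents that add atoms: none
Why: Weinreb ketone synthesis: the chelated adduct 16 does not collapse until the quench, so the acetylide adds once only; the cold quench keeps the released amine from adding to the ynone.

Step 10
Reactants: 17 (6S)-6-Ar-1,8-bis(trimethylsilyl)octa-1,7-diyn-3-one
Product: 18 2-[(3S)-3-Ar-5-(trimethylsilyl)pent-4-yn-1-yl]-2-[(trimethylsilyl)ethynyl]-1,3-dioxolane
Conditions: (TMSOCH2)2, TMSOTf (5 mol %), CH2Cl2, −78 → −20 °C; then pyridine
Reagents that add atoms: 1,2-bis(trimethylsilyloxy)ethane, C[Si](C)(C)OCCO[Si](C)(C)C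
Why: Aprotic ketalization with the bis-silyl ether of ethylene glycol under silyl triflate catalysis; formation of the disiloxane drives it at low temperature, where conjugate addition to the ynone and cleavage of the benzyl ether do not compete.

Step 11
Reactants: 18 2-[(3S)-3-Ar-5-(trimethylsilyl)pent-4-yn-1-yl]-2-[(trimethylsilyl)ethynyl]-1,3-dioxolane
Product: 19 2-[(3R)-3-Ar-pent-4-yn-1-yl]-2-ethynyl-1,3-dioxolane
Conditions: K2CO3, MeOH/THF, 0 °C → rt
Reagents that add atoms: none
Why: Methanolysis of both alkynyl C–Si bonds; carbonate in methanol is too weak a base to remove the propargylic, benzylic C4–H at a useful rate, so neither racemization nor isomerization to an allene is expected.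

Step 12
Reactants: 19 2-[(3R)-3-Ar-pent-4-yn-1-yl]-2-ethynyl-1,3-dioxolane
Product: 21 2-[(3R)-3-Ar-5-(4,4,5,5-tetramethyl-1,3,2-dioxaborolan-2-yl)pent-4-yn-1-yl]-2-[(4,4,5,5-tetramethyl-1,3,2-dioxaborolan-2-yl)ethynyl]-1,3-dioxolane, via bis-borate 20 (not isolated)
Conditions: n-BuLi (2.05 equiv), THF, −78 °C; i-PrOBpin (2.2 equiv), −78 °C; HCl·Et2O (2.2 equiv), −78 °C → rt; filtration under argon
Reagents that add atoms: 2-isopropoxy-4,4,5,5-tetramethyl-1,3,2-dioxaborolane, CC(C)OB1OC(C)(C)C(C)(C)O1
Why: Standard synthesis of alkynyl pinacol boronates: double deprotonation of the terminal alkynes, B–C bond formation with the borate ester and cleavage of the isopropoxy ate complex 20 by anhydrous acid. The acetylenic protons are more acidic than C4–H by several pK units, so with two equivalents of base at −78 °C C4 should stay intact; 21 is moisture-sensitive and is used without chromatography.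

Step 13
Reactants: 21 2-[(3R)-3-Ar-5-(pinacolboryl)pent-4-yn-1-yl]-2-[(pinacolboryl)ethynyl]-1,3-dioxolane; 22 acetylene
Product: 23 (4'S)-4'-Ar-5',8'-bis(4,4,5,5-tetramethyl-1,3,2-dioxaborolan-2-yl)-3',4'-dihydro-2'H-spiro[[1,3]dioxolane-2,1'-naphthalene]
Conditions: CpCo(CO)2 (20 mol %), 22 (1 atm, slow stream), toluene, 110 °C, hν (visible), 21 added over 6 h
Reagents that add atoms: none
Why: CpCo(CO)2 loses CO under heat and light, and the CpCo fragment (monovalent cobalt) binds both alkynes of 21; oxidative coupling gives a cobaltacyclopentadiene of trivalent cobalt and with it the C4a–C8a bond. Ring B closes in this event as a six-membered carbocycle because the four-atom tether C1–C4 holds the alkynes together, which also places both boryl groups α to cobalt. Acetylene 22 is then taken up by insertion or [4+2] addition, and reductive elimination forms C5–C6 and C7–C8, closes the benzene ring A and releases CpCo. The closest known reactions are cobalt-mediated cocyclizations of α,ω-diynes with alkynes (1,7-diynes give tetralins), cyclotrimerizations of alkynyl pinacol boronates, and cobaltacyclopentadienes that carry boryl groups on both α-carbons. No stereocentre is formed; C4 is a spectator whose C–H bond is not touched under these neutral conditions. The selectivity needed is cross-trimerization over self-coupling of 21: the bulky boronate ends and the branched propargylic carbons C1 and C4 slow intermolecular reaction and favour cyclization, and slow addition into acetylene-saturated solution keeps 21 dilute. Trimerization of 22 gives only benzene, and regiochemistry does not arise because 22 is symmetric and the tether fixes the diyne.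

Step 14
Reactants: 23 (4'S)-4'-Ar-5',8'-bis(pinacolboryl)-3',4'-dihydro-2'H-spiro[[1,3]dioxolane-2,1'-naphthalene]
Product: 25 (4S)-4-Ar-5,8-dihydroxy-3,4-dihydronaphthalen-1(2H)-one, via hydroquinone ketal 24 (not isolated)
Conditions: 30 % H2O2, 2 M NaOH, THF, 0 °C, argon; aq. Na2S2O3 then Na2S2O4; then 2 M HCl, THF, rt
Reagents that add atoms: hydrogen peroxide, OO; water, O
Why: Oxidation of both aryl C–B bonds by hydroperoxide (1,2-shift of the aryl group from boron to oxygen) gives the hydroquinone, and the reductive quench returns any quinone. Acid then hydrolyses the dioxolane quickly because the oxocarbenium ion is stabilized by the electron-rich ring; the acylhydroquinone 25 is less easily oxidized than 24, which is why 24 is not isolated.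

Step 15
Reactants: 25 (4S)-4-Ar-5,8-dihydroxy-3,4-dihydronaphthalen-1(2H)-one
Product: 26 (4S)-5,8-dihydroxy-4-(4-hydroxy-8-methoxynaphthalen-1-yl)-3,4-dihydronaphthalen-1(2H)-one
Conditions: H2 (1 atm), 10 % Pd/C, EtOAc/MeOH, rt
Reagents that add atoms: none
Why: Hydrogenolysis of the aryl benzyl ether; the hydrogen-bonded aryl ketone and the C4–aryl bonds are not reduced at atmospheric pressure if the reaction is stopped once 25 is consumed.

## Compound list

1 | 1,5-dimethoxynaphthalene | COc1cccc2c(OC)cccc12 | starting material
2 | N-[(4,8-dimethoxynaphthalen-1-yl)methylidene]-N-methylmethanaminium chloride | COc1ccc(C=[N+](C)C)c2c(OC)cccc12.[Cl-] | intermediate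
3 | 4,8-dimethoxynaphthalene-1-carbaldehyde | COc1ccc(C=O)c2c(OC)cccc12 | intermediate
4 | 4-hydroxy-8-methoxynaphthalene-1-carbaldehyde | COc1cccc2c(O)ccc(C=O)c12 | intermediate
5 | 4-(benzyloxy)-8-methoxynaphthalene-1-carbaldehyde | COc1cccc2c(OCc3ccccc3)ccc(C=O)c12 | intermediate
6 | 2,2-dimethyl-1,3-dioxane-4,6-dione (Meldrum's acid) | CC1(C)OC(=O)CC(=O)O1 | starting material
7 | 5-{[4-(benzyloxy)-8-methoxynaphthalen-1-yl]methylidene}-2,2-dimethyl-1,3-dioxane-4,6-dione | COc1cccc2c(OCc3ccccc3)ccc(C=C3C(=O)OC(C)(C)OC3=O)c12 | intermediate
8 | ethynyl(trimethyl)silane (trimethylsilylacetylene) | C#C[Si](C)(C)C | starting material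
9 | 5-{(1S)-1-[4-(benzyloxy)-8-methoxynaphthalen-1-yl]-3-(trimethylsilyl)prop-2-yn-1-yl}-2,2-dimethyl-1,3-dioxane-4,6-dione | COc1cccc2c(OCc3ccccc3)ccc([C@@H](C#C[Si](C)(C)C)C3C(=O)OC(C)(C)OC3=O)c12 | intermediate
10 | 2-{(1S)-1-[4-(benzyloxy)-8-methoxynaphthalen-1-yl]-3-(trimethylsilyl)prop-2-yn-1-yl}propanedioic acid | COc1cccc2c(OCc3ccccc3)ccc([C@@H](C#C[Si](C)(C)C)C(C(=O)O)C(=O)O)c12 | intermediate
11 | (3S)-3-[4-(benzyloxy)-8-methoxynaphthalen-1-yl]-5-(trimethylsilyl)pent-4-ynoic acid | COc1cccc2c(OCc3ccccc3)ccc([C@@H](C#C[Si](C)(C)C)CC(=O)O)c12 | intermediate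
12 | (3S)-3-[4-(benzyloxy)-8-methoxynaphthalen-1-yl]-5-(trimethylsilyl)pent-4-ynoic ethyl carbonic anhydride | COc1cccc2c(OCc3ccccc3)ccc([C@@H](C#C[Si](C)(C)C)CC(=O)OC(=O)OCC)c12 | intermediate
13 | (4S)-4-[4-(benzyloxy)-8-methoxynaphthalen-1-yl]-1-diazo-6-(trimethylsilyl)hex-5-yn-2-one | COc1cccc2c(OCc3ccccc3)ccc([C@@H](C#C[Si](C)(C)C)CC(=O)C=[N+]=[N-])c12 | intermediate
14 | (4S)-4-[4-(benzyloxy)-8-methoxynaphthalen-1-yl]-6-(trimethylsilyl)hex-1-en-5-yn-1-one (ketene) | COc1cccc2c(OCc3ccccc3)ccc([C@@H](C#C[Si](C)(C)C)CC=C=O)c12 | intermediate
15 | (4S)-4-[4-(benzyloxy)-8-methoxynaphthalen-1-yl]-N-methoxy-N-methyl-6-(trimethylsilyl)hex-5-ynamide | COc1cccc2c(OCc3ccccc3)ccc([C@@H](C#C[Si](C)(C)C)CCC(=O)N(C)OC)c12 | intermediate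
16 | lithium (6S)-6-[4-(benzyloxy)-8-methoxynaphthalen-1-yl]-3-[methoxy(methyl)amino]-1,8-bis(trimethylsilyl)octa-1,7-diyn-3-olate (both C3 epimers) | COc1cccc2c(OCc3ccccc3)ccc([C@@H](C#C[Si](C)(C)C)CCC(O[Li])(N(C)OC)C#C[Si](C)(C)C)c12 | intermediate
17 | (6S)-6-[4-(benzyloxy)-8-methoxynaphthalen-1-yl]-1,8-bis(trimethylsilyl)octa-1,7-diyn-3-one | COc1cccc2c(OCc3ccccc3)ccc([C@@H](C#C[Si](C)(C)C)CCC(=O)C#C[Si](C)(C)C)c12 | intermediate
18 | 2-{(3S)-3-[4-(benzyloxy)-8-methoxynaphthalen-1-yl]-5-(trimethylsilyl)pent-4-yn-1-yl}-2-[(trimethylsilyl)ethynyl]-1,3-dioxolane | COc1cccc2c(OCc3ccccc3)ccc([C@@H](C#C[Si](C)(C)C)CCC3(C#C[Si](C)(C)C)OCCO3)c12 | intermediate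
19 | 2-{(3R)-3-[4-(benzyloxy)-8-methoxynaphthalen-1-yl]pent-4-yn-1-yl}-2-ethynyl-1,3-dioxolane | COc1cccc2c(OCc3ccccc3)ccc([C@@H](C#C)CCC3(C#C)OCCO3)c12 | intermediate
20 | dilithium bis[alkynyl(isopropoxy)(pinacolato)borate] derived from 19, (3R), each alkyne terminus carrying B(O-i-Pr)(pin) | COc1cccc2c(OCc3ccccc3)ccc([C@@H](C#C[B-]3(OC(C)C)OC(C)(C)C(C)(C)O3)CCC3(C#C[B-]4(OC(C)C)OC(C)(C)C(C)(C)O4)OCCO3)c12.[Li+].[Li+] | intermediate
21 | 2-{(3R)-3-[4-(benzyloxy)-8-methoxynaphthalen-1-yl]-5-(4,4,5,5-tetramethyl-1,3,2-dioxaborolan-2-yl)pent-4-yn-1-yl}-2-[(4,4,5,5-tetramethyl-1,3,2-dioxaborolan-2-yl)ethynyl]-1,3-dioxolane | COc1cccc2c(OCc3ccccc3)ccc([C@@H](C#CB3OC(C)(C)C(C)(C)O3)CCC3(C#CB4OC(C)(C)C(C)(C)O4)OCCO3)c12 | intermediate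
22 | acetylene (ethyne) | C#C | starting material
23 | (4'S)-4'-[4-(benzyloxy)-8-methoxynaphthalen-1-yl]-5',8'-bis(4,4,5,5-tetramethyl-1,3,2-dioxaborolan-2-yl)-3',4'-dihydro-2'H-spiro[[1,3]dioxolane-2,1'-naphthalene] | COc1cccc2c(OCc3ccccc3)ccc([C@@H]3CCC4(OCCO4)c4c(B5OC(C)(C)C(C)(C)O5)ccc(B5OC(C)(C)C(C)(C)O5)c43)c12 | intermediate
24 | (4'S)-4'-[4-(benzyloxy)-8-methoxynaphthalen-1-yl]-3',4'-dihydro-2'H-spiro[[1,3]dioxolane-2,1'-naphthalene]-5',8'-diol | COc1cccc2c(OCc3ccccc3)ccc([C@@H]3CCC4(OCCO4)c4c(O)ccc(O)c43)c12 | intermediate
25 | (4S)-4-[4-(benzyloxy)-8-methoxynaphthalen-1-yl]-5,8-dihydroxy-3,4-dihydronaphthalen-1(2H)-one | COc1cccc2c(OCc3ccccc3)ccc([C@@H]3CCC(=O)c4c(O)ccc(O)c43)c12 | intermediate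
26 | (4S)-5,8-dihydroxy-4-(4-hydroxy-8-methoxynaphthalen-1-yl)-3,4-dihydronaphthalen-1(2H)-one | COc1cccc2c(O)ccc([C@@H]3CCC(=O)c4c(O)ccc(O)c43)c12 | target

## Step count and risks

Total: 15 steps. Longest linear sequence: 15 steps (from 1; 6, 8 and 22 are commercial).

**Step 13 (key step).** Both alkyne termini and both propargylic carbons of 21 are substituted, so the intramolecular oxidative coupling may be slow. The catalyst could then spend itself trimerizing acetylene, or one alkyne of 21 could insert into an acetylene-derived cobaltacycle and give an open co-trimer with ring B unclosed. Traces of water would also protodeboronate the alkynyl boronates and remove the oxygen handles. The fallback sets out from 21 and returns at 23. Gaseous acetylene is replaced by vinyl acetate as a liquid two-carbon partner under a cationic catalyst of monovalent rhodium, [Rh(cod)2]BF4/BINAP. The diyne and the alkene are coupled to the acetoxycyclohexadiene (4'S)-6'-acetoxy-4'-Ar-5',8'-bis(pinacolboryl)-3',4',6',7'-tetrahydro-2'H-spiro[[1,3]dioxolane-2,1'-naphthalene] F1 (epimers; the 7'-acetate behaves alike), which aromatizes to 23 by loss of acetic acid. The partner cannot trimerize by itself and can be used as co-solvent, so the competition that threatens the cobalt reaction is removed.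

**Step 5.** The peri-methoxy group twists the naphthyl ring and crowds the alkylidene carbon of 7, so slow insertion and poor facial discrimination are the likely failures. The fallback sets out from 7 and returns at 11. Uncatalysed 1,4-addition of (trimethylsilyl)ethynylmagnesium bromide to 7 gives racemic 5-[1-Ar-3-(trimethylsilyl)prop-2-yn-1-yl]-2,2-dimethyl-1,3-dioxane-4,6-dione F2. Hydrolysis and decarboxylation as in step 6 give racemic 3-Ar-5-(trimethylsilyl)pent-4-ynoic acid F3. The (S)-acid is separated by crystallization of its salt with one enantiomer of 1-phenylethylamine, chosen so that the crystals are 1-phenylethanaminium (3S)-3-Ar-5-(trimethylsilyl)pent-4-ynoate F4, and acidification gives 11.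

**Step 2.** The thiolate may cleave the 8-methyl ether as well, or add to the aldehyde, so loss of regioselectivity or of the formyl group is the risk. The fallback sets out from 3 and returns at 5. Exhaustive demethylation with BBr3 gives 4,8-dihydroxynaphthalene-1-carbaldehyde F5. The 4-hydroxyl, more acidic and not hydrogen-bonded to the carbonyl, is benzylated selectively (BnBr, KHCO3, DMF), as is known for 2,4-dihydroxybenzaldehyde, to give 4-(benzyloxy)-8-hydroxynaphthalene-1-carbaldehyde F6. Methylation of the remaining hydroxyl (MeI, K2CO3, DMF) gives 5.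

**Step 12.** Excess organolithium can remove the propargylic, benzylic C4–H, which would lead to racemization through a propargyl/allenyl anion; hydrolysis of 21 during isolation is the second risk. The fallback sets out from 19 and returns at 21. It is a base-free catalytic dehydrogenative borylation of both terminal alkynes with pinacolborane, using the carbene complex (CAAC)CuOTf of monovalent copper with catalytic Et3N. It forms the C(sp)–B bonds with evolution of hydrogen, never generates a free carbanion, and passes through no new isolated compound.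

**Step 14.** Under alkaline peroxide the electron-rich hydroquinone 24 may be oxidized on to the quinone, and the hindered C5–B bond may react incompletely, which would give mixtures. The fallback sets out from 23 and returns at 24. After the C–B oxidation the crude material is deliberately taken to the quinone with Ag2O, giving (4'S)-4'-Ar-3',4'-dihydro-2'H-spiro[[1,3]dioxolane-2,1'-naphthalene]-5',8'-dione F7, which is stable and can be purified. Reduction with Na2S2O4 gives 24, and acid completes step 14.

## Further compounds

F1 | step 13 | (4'S)-4'-[4-(benzyloxy)-8-methoxynaphthalen-1-yl]-5',8'-bis(4,4,5,5-tetramethyl-1,3,2-dioxaborolan-2-yl)-3',4',6',7'-tetrahydro-2'H-spiro[[1,3]dioxolane-2,1'-naphthalen]-6'-yl acetate (C6' epimers) | COc1cccc2c(OCc3ccccc3)ccc([C@@H]3CCC4(OCCO4)C4=C(B5OC(C)(C)C(C)(C)O5)CC(OC(C)=O)C(B5OC(C)(C)C(C)(C)O5)=C43)c12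
F2 | step 5 | racemic 5-{1-[4-(benzyloxy)-8-methoxynaphthalen-1-yl]-3-(trimethylsilyl)prop-2-yn-1-yl}-2,2-dimethyl-1,3-dioxane-4,6-dione | COc1cccc2c(OCc3ccccc3)ccc(C(C#C[Si](C)(C)C)C3C(=O)OC(C)(C)OC3=O)c12
F3 | step 5 | racemic 3-[4-(benzyloxy)-8-methoxynaphthalen-1-yl]-5-(trimethylsilyl)pent-4-ynoic acid | COc1cccc2c(OCc3ccccc3)ccc(C(C#C[Si](C)(C)C)CC(=O)O)c12
F4 | step 5 | 1-phenylethanaminium (3S)-3-[4-(benzyloxy)-8-methoxynaphthalen-1-yl]-5-(trimethylsilyl)pent-4-ynoate (one amine enantiomer, its stereochemistry not shown) | COc1cccc2c(OCc3ccccc3)ccc([C@@H](C#C[Si](C)(C)C)CC(=O)[O-])c12.CC([NH3+])c1ccccc1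
F5 | step 2 | 4,8-dihydroxynaphthalene-1-carbaldehyde | O=Cc1ccc(O)c2cccc(O)c12
F6 | step 2 | 4-(benzyloxy)-8-hydroxynaphthalene-1-carbaldehyde | O=Cc1ccc(OCc2ccccc2)c2cccc(O)c12
F0 | step 12 | none | none
F7 | step 14 | (4'S)-4'-[4-(benzyloxy)-8-methoxynaphthalen-1-yl]-3',4'-dihydro-2'H-spiro[[1,3]dioxolane-2,1'-naphthalene]-5',8'-dione | COc1cccc2c(OCc3ccccc3)ccc([C@@H]3CCC4(OCCO4)C4=C3C(=O)C=CC4=O)c12
A1 | alternative 1 | methyl (4S)-4-[2,5-bis(benzyloxy)phenyl]-4-(4-hydroxy-8-methoxynaphthalen-1-yl)butanoate | COc1cccc2c(O)ccc([C@@H](c3cc(OCc4ccccc4)ccc3OCc3ccccc3)CCC(=O)OC)c12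
A2 | alternative 1 | methyl (4R)-4-[2,5-bis(benzyloxy)phenyl]-4-(furan-2-yl)butanoate | o1cccc1[C@@H](c1cc(OCc2ccccc2)ccc1OCc1ccccc1)CCC(=O)OC
A3 | alternative 1 | 3-methoxybenzyne (3-methoxy-1,2-didehydrobenzene) | COC1=CC=CC#C1
A4 | alternative 2 | (5S)-7-(benzyloxy)-5-[4-(benzyloxy)-8-methoxynaphthalen-1-yl]-4,5-dihydro-1-benzoxepin-2(3H)-one | COc1cccc2c(OCc3ccccc3)ccc([C@@H]3CCC(=O)Oc4ccc(OCc5ccccc5)cc43)c12
A5 | alternative 2 | 4-(benzyloxy)-6-{[4-(benzyloxy)-8-methoxynaphthalen-1-yl]methylidene}cyclohexa-2,4-dien-1-one | COc1cccc2c(OCc3ccccc3)ccc(C=C3C=C(OCc4ccccc4)C=CC3=O)c12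
A6 | alternative 2 | acrolein (prop-2-enal) | C=CC=O
A7 | alternative 3 | (1S,4S)-5,8-bis(benzyloxy)-4-[4-(benzyloxy)-8-methoxynaphthalen-1-yl]-1-[(tert-butyldimethylsilyl)oxy]-1,4-dihydronaphthalene (cis) | COc1cccc2c(OCc3ccccc3)ccc([C@@H]3C=C[C@H](O[Si](C)(C)C(C)(C)C)c4c(OCc5ccccc5)ccc(OCc5ccccc5)c43)c12
A8 | alternative 3 | 1,4-bis(benzyloxy)-2-{(1S)-1-[4-(benzyloxy)-8-methoxynaphthalen-1-yl]prop-2-en-1-yl}-3-{(1S)-1-[(tert-butyldimethylsilyl)oxy]prop-2-en-1-yl}benzene | COc1cccc2c(OCc3ccccc3)ccc([C@H](C=C)c3c(OCc4ccccc4)ccc(OCc4ccccc4)c3[C@H](C=C)O[Si](C)(C)C(C)(C)C)c12
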